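The synthesis disconnects the C3–C4 CH2–CH2 bond of the cyclohexane ring of the 6-oxabicyclo[3.2.1]octan-7-one, together with the O6–C5 bond of its γ-lactone ring. Bridgehead C5 carries both the lactone oxygen and the isopropenyl group. It is therefore a masked tertiary allyl cation, the product of adding a CH2 radical to the CH2 terminus of a 2,3-disubstituted butadiene. One photocatalytic radical–polar crossover should convert an open-chain primary iodide bearing that diene and a quaternary methyl ester into the bicycle. This closes carbocycle and lactone and fixes C5. The precursor's three stereocentres come from (S)-β-methyl-γ-butyrolactone and a cyclic-orthoester Claisen rearrangement. The butenolide is coupled on last.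

Key step: step 10

Assumption: (S)-β-methyl-γ-butyrolactone, tert-butyl(2-iodoethoxy)dimethylsilane and 3-bromofuran-2(5H)-one are taken as catalogue chemicals.

Step 1
Reactants: 1 pent-4-ynoic acid
Product: 3 6-hydroxyhex-4-ynoic acid, via dilithium salt 2 (not isolated)
Conditions: n-BuLi (2.1 equiv), THF, −78 to 0 °C; (CH2O)n, 0 °C to rt; aq HCl
Reagents that add atoms: formaldehyde (from paraformaldehyde), C=O
Why: Alkynylation of an aldehyde: the carboxylate/acetylide dianion should add to formaldehyde at the acetylide carbon only, because the carboxylate shields its own α-position.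

Step 2
Reactants: 3 6-hydroxyhex-4-ynoic acid
Product: 4 methyl 6-hydroxyhex-4-ynoate
Conditions: MeOH, H2SO4 (cat.), reflux
Reagents that add atoms: methanol, CO
Why: Fischer esterification of an unhindered acid, which the propargylic alcohol and the alkyne tolerate.

Step 3
Reactants: 4 methyl 6-hydroxyhex-4-ynoate
Product: 5 methyl (4Z)-6-hydroxy-5-(tributylstannyl)hex-4-enoate
Conditions: Bu3SnH (1.1 equiv), [Cp*RuCl]4 (2 mol %), CH2Cl2, rt
Reagents that add atoms: tributyltin hydride, CCCC[SnH](CCCC)CCCC
Why: Hydroxyl-directed ruthenium-catalysed trans-hydrostannation should place tin on the alkyne carbon next to CH2OH and hydrogen anti to it, which fixes the ester chain cis to tin.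

Step 4
Reactants: 5 methyl (4Z)-6-hydroxy-5-(tributylstannyl)hex-4-enoate; 6 2-bromopropene
Product: 7 methyl (4E)-5-(hydroxymethyl)-6-methylhepta-4,6-dienoate
Conditions: Pd(PPh3)4 (5 mol %), CuI (10 mol %), CsF (2 equiv), DMF, 45 °C
Reagents that add atoms: none
Why: Stille coupling proceeds with retention at the alkenyl tin carbon, so the ester chain ends cis to the new isopropenyl group and trans to CH2OH, while CuI and fluoride speed up transmetalation of the hindered stannane.

Step 5
Reactants: 8 (4S)-4-methyloxolan-2-one; 9 tert-butyl(2-iodoethoxy)dimethylsilane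
Product: 11 (3S,4S)-3-[2-(tert-butyldimethylsilyloxy)ethyl]-4-methyloxolan-2-one, via lithium enolate 10 (not isolated)
Conditions: LiN(iPr)2 (1.05 equiv), THF, −78 °C; 9, DMPU, −78 to −20 °C
Reagents that add atoms: none
Why: Lactone enolate alkylation (SN2) should occur anti to the β-methyl group to give the trans lactone, and this α-centre is planarised again in step 7.

Step 6
Reactants: 11 (3S,4S)-3-[2-(tert-butyldimethylsilyloxy)ethyl]-4-methyloxolan-2-one
Product: 13 (3S,4S)-3-[2-(tert-butyldimethylsilyloxy)ethyl]-2,2-dimethoxy-4-methyloxolane, via O-methyl lactonium tetrafluoroborate 12 (not isolated)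
Conditions: Me3OBF4 (1.3 equiv), CH2Cl2, rt; NaOMe, MeOH, −78 to 0 °C
Reagents that add atoms: trimethyloxonium tetrafluoroborate, C[O+](C)C.F[B-](F)(F)F; sodium methoxide, C[O-].[Na+]
Why: O-Methylation of the lactone carbonyl followed by addition of methoxide to the dialkoxycarbenium ion is the standard route to cyclic orthoesters, and any 2-methoxy-4,5-dihydrofuran formed by deprotonation is equally competent in step 7.

Step 7
Reactants: 13 (3S,4S)-3-[2-(tert-butyldimethylsilyloxy)ethyl]-2,2-dimethoxy-4-methyloxolane; 7 methyl (4E)-5-(hydroxymethyl)-6-methylhepta-4,6-dienoate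
Product: 16 methyl (4S)-4-{(3S,4S)-3-[2-(tert-butyldimethylsilyloxy)ethyl]-4-methyl-2-oxooxolan-3-yl}-6-methyl-5-methylidenehept-6-enoate, via mixed orthoester 14 (not isolated), via ketene acetal 15 (not isolated)
Conditions: pivalic acid (10 mol %), xylenes, 140 °C, 4 Å sieves (removal of MeOH)
Reagents that add atoms: none
Why: Johnson–Claisen rearrangement of a cyclic orthoester: the dihydrofuran ring of 15 fixes the ketene-acetal geometry, the allyl unit should add anti to the ring methyl group (sets the quaternary carbon), and the chair transition state with the E-alkene places the ester chain pseudo-equatorial (sets the adjacent CH) while unveiling the 2,3-disubstituted diene.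

Step 8
Reactants: 16 methyl (4S)-4-{(3S,4S)-3-[2-(tert-butyldimethylsilyloxy)ethyl]-4-methyl-2-oxooxolan-3-yl}-6-methyl-5-methylidenehept-6-enoate
Product: 18 dimethyl (2S,3S)-2-[2-(tert-butyldimethylsilyloxy)ethyl]-2-[(2S)-1-hydroxypropan-2-yl]-3-(3-methylbuta-1,3-dien-2-yl)hexanedioate, via dipotassium salt 17 (not isolated)
Conditions: KOH (2.1 equiv), MeOH/H2O, 40 °C; evaporate and dry; MeI (3 equiv), DMF, 0 °C; used crude at once
Reagents that add atoms: potassium hydroxide, [K+].[OH-]; iodomethane, CI
Why: Saponification opens the lactone by acyl–oxygen cleavage and also hydrolyses the side-chain ester, and SN2 O-methylation of both carboxylates restores that ester and locks the quaternary carboxyl group as CO2Me without touching a stereocentre.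

Step 9
Reactants: 18 dimethyl (2S,3S)-2-[2-(tert-butyldimethylsilyloxy)ethyl]-2-[(2S)-1-hydroxypropan-2-yl]-3-(3-methylbuta-1,3-dien-2-yl)hexanedioate
Product: 19 dimethyl (2S,3S)-2-[2-(tert-butyldimethylsilyloxy)ethyl]-2-[(2S)-1-iodopropan-2-yl]-3-(3-methylbuta-1,3-dien-2-yl)hexanedioate
Conditions: PPh3, I2, imidazole (premixed), CH2Cl2, 0 °C
Reagents that add atoms: iodine, [I][I]
Why: Appel-type iodination with the premixed phosphorane should convert the primary alcohol faster than the γ-hydroxy ester can re-lactonise and leaves no free iodine to attack the diene.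

Step 10
Reactants: 19 dimethyl (2S,3S)-2-[2-(tert-butyldimethylsilyloxy)ethyl]-2-[(2S)-1-iodopropan-2-yl]-3-(3-methylbuta-1,3-dien-2-yl)hexanedioate
Product: 20 methyl 3-[(1R,2R,5S,8R)-1-[2-(tert-butyldimethylsilyloxy)ethyl]-2-methyl-7-oxo-5-(prop-1-en-2-yl)-6-oxabicyclo[3.2.1]octan-8-yl]propanoate
Conditions: 10-phenylphenothiazine (5 mol %), NaHCO3 (solid), MeCN (5 mM), 390 nm LEDs, 25 °C, argon
Reagents that add atoms: none
Why: Proposed new method: the excited phenothiazine should reduce the primary C–I bond, the CH2 radical should add to the free CH2 terminus of the 2,3-disubstituted diene, and the resulting allyl radical should be oxidised by the catalyst radical cation to a tertiary allyl cation that the quaternary CO2Me captures through its carbonyl oxygen, iodide then removing the O-methyl group as MeI, so the step is redox-neutral. The closest known reaction types are the photocatalytic atom-transfer cyclisation of unactivated alkyl iodides, the light-driven radical Heck/allylic substitution cascade of 1,3-dienes and the lactonisation of γ-halo esters with loss of alkyl halide. The carbocycle closes 6-endo-trig (5-exo attack on the fully substituted diene carbon would forgo allyl stabilisation) and the lactone closes 5-exo-trig on the allyl cation. The only new stereocentre, bridgehead C5, is dictated by the quaternary centre: in the chair with the methyl, silyloxyethyl and ester-propyl groups equatorial the CO2Me is axial and 1,3-diaxial to C5, so it can reach one face only. The step needs capture by this ester rather than by the flexible CH2CH2CO2Me (preorganised five-ring against floppy six-ring closure), attack at the tertiary rather than the primary allyl terminus (five- against seven-membered lactone), and cyclisation faster than 1,5-hydrogen transfer from the OCH2 group, which the diene acceptor and the quaternary centre should secure.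

Step 11
Reactants: 20 methyl 3-[(1R,2R,5S,8R)-1-[2-(tert-butyldimethylsilyloxy)ethyl]-2-methyl-7-oxo-5-(prop-1-en-2-yl)-6-oxabicyclo[3.2.1]octan-8-yl]propanoate
Product: 21 methyl 3-[(1R,2R,5S,8R)-1-(2-bromoethyl)-2-methyl-7-oxo-5-(prop-1-en-2-yl)-6-oxabicyclo[3.2.1]octan-8-yl]propanoate
Conditions: Ph3PBr2 (1.5 equiv), CH2Cl2, 0 °C to rt
Reagents that add atoms: dibromotriphenylphosphorane, BrP(Br)(c1ccccc1)(c1ccccc1)c1ccccc1
Why: Dibromotriphenylphosphorane converts primary silyl ethers directly into bromides (alkoxyphosphonium formation, then SN2) and should leave the hindered 1,1-disubstituted alkene, the lactone and the ester alone.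

Step 12
Reactants: 21 methyl 3-[(1R,2R,5S,8R)-1-(2-bromoethyl)-2-methyl-7-oxo-5-(prop-1-en-2-yl)-6-oxabicyclo[3.2.1]octan-8-yl]propanoate; 22 3-bromofuran-2(5H)-one
Product: 24 methyl 3-[(1R,2R,5S,8R)-2-methyl-7-oxo-1-[2-(2-oxo-2,5-dihydrofuran-3-yl)ethyl]-5-(prop-1-en-2-yl)-6-oxabicyclo[3.2.1]octan-8-yl]propanoate, via alkylzinc bromide 23 (not isolated)
Conditions: Zn dust, LiCl, THF, 45 °C; 22, PdCl2(dppf) (5 mol %), THF, rt
Reagents that add atoms: none
Why: Negishi coupling: zinc insertion tolerates ester and lactone, the chelating ligand suppresses β-hydride elimination, oxidative addition into the α-bromo enoate is fast, and room temperature should keep zerovalent palladium from ionising the hindered tertiary allylic lactone.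

Compound list
1 | pent-4-ynoic acid | C#CCCC(=O)O | starting material
2 | lithium 5-lithiopent-4-ynoate | [Li]C#CCCC(=O)O[Li] | intermediate
3 | 6-hydroxyhex-4-ynoic acid | OCC#CCCC(=O)O | intermediate
4 | methyl 6-hydroxyhex-4-ynoate | COC(=O)CCC#CCO | intermediate
5 | methyl (4Z)-6-hydroxy-5-(tributylstannyl)hex-4-enoate | COC(=O)CC/C=C(/CO)[Sn](CCCC)(CCCC)CCCC | intermediate
6 | 2-bromopropene | CC(Br)=C | starting material
7 | methyl (4E)-5-(hydroxymethyl)-6-methylhepta-4,6-dienoate | COC(=O)CC/C=C(/CO)C(C)=C | intermediate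
8 | (4S)-4-methyloxolan-2-one | O=C1OC[C@@H](C)C1 | starting material
9 | tert-butyl(2-iodoethoxy)dimethylsilane | CC(C)(C)[Si](C)(C)OCCI | starting material
10 | lithium enolate of 8 | [Li]OC1=C[C@H](C)CO1 | intermediate
11 | (3S,4S)-3-[2-(tert-butyldimethylsilyloxy)ethyl]-4-methyloxolan-2-one | O=C1OC[C@@H](C)[C@@H]1CCO[Si](C)(C)C(C)(C)C | intermediate
12 | O-methyl lactonium tetrafluoroborate of 11 | COC1=[O+]C[C@@H](C)[C@@H]1CCO[Si](C)(C)C(C)(C)C.F[B-](F)(F)F | intermediate
13 | (3S,4S)-3-[2-(tert-butyldimethylsilyloxy)ethyl]-2,2-dimethoxy-4-methyloxolane | COC1(OC)OC[C@@H](C)[C@@H]1CCO[Si](C)(C)C(C)(C)C | intermediate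
14 | mixed orthoester (one methoxy group of 13 replaced by the oxygen of 7, epimers at the orthoester carbon) | COC(=O)CC/C=C(/COC1(OC)OC[C@@H](C)[C@@H]1CCO[Si](C)(C)C(C)(C)C)C(C)=C | intermediate
15 | ketene acetal, methyl (4E)-5-({[(4S)-3-[2-(tert-butyldimethylsilyloxy)ethyl]-4-methyl-4,5-dihydrofuran-2-yl]oxy}methyl)-6-methylhepta-4,6-dienoate | COC(=O)CC/C=C(/COC1=C(CCO[Si](C)(C)C(C)(C)C)[C@H](C)CO1)C(C)=C | intermediate
16 | methyl (4S)-4-{(3S,4S)-3-[2-(tert-butyldimethylsilyloxy)ethyl]-4-methyl-2-oxooxolan-3-yl}-6-methyl-5-methylidenehept-6-enoate | O=C1OC[C@@H](C)[C@]1(CCO[Si](C)(C)C(C)(C)C)[C@H](C(=C)C(C)=C)CCC(=O)OC | intermediate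
17 | dipotassium salt of the ring-opened hydroxy diacid | [K+].[K+].OC[C@@H](C)[C@@](CCO[Si](C)(C)C(C)(C)C)(C(=O)[O-])[C@H](C(=C)C(C)=C)CCC(=O)[O-] | intermediate
18 | dimethyl (2S,3S)-2-[2-(tert-butyldimethylsilyloxy)ethyl]-2-[(2S)-1-hydroxypropan-2-yl]-3-(3-methylbuta-1,3-dien-2-yl)hexanedioate | OC[C@@H](C)[C@@](CCO[Si](C)(C)C(C)(C)C)(C(=O)OC)[C@H](C(=C)C(C)=C)CCC(=O)OC | intermediate
19 | dimethyl (2S,3S)-2-[2-(tert-butyldimethylsilyloxy)ethyl]-2-[(2S)-1-iodopropan-2-yl]-3-(3-methylbuta-1,3-dien-2-yl)hexanedioate | IC[C@@H](C)[C@@](CCO[Si](C)(C)C(C)(C)C)(C(=O)OC)[C@H](C(=C)C(C)=C)CCC(=O)OC | intermediate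
20 | methyl 3-[(1R,2R,5S,8R)-1-[2-(tert-butyldimethylsilyloxy)ethyl]-2-methyl-7-oxo-5-(prop-1-en-2-yl)-6-oxabicyclo[3.2.1]octan-8-yl]propanoate | C=C(C)[C@@]12CC[C@@H](C)[C@@](CCO[Si](C)(C)C(C)(C)C)(C(=O)O1)[C@H]2CCC(=O)OC | intermediate
21 | methyl 3-[(1R,2R,5S,8R)-1-(2-bromoethyl)-2-methyl-7-oxo-5-(prop-1-en-2-yl)-6-oxabicyclo[3.2.1]octan-8-yl]propanoate | C=C(C)[C@@]12CC[C@@H](C)[C@@](CCBr)(C(=O)O1)[C@H]2CCC(=O)OC | intermediate
22 | 3-bromofuran-2(5H)-one | O=C1OCC=C1Br | starting material
23 | alkylzinc bromide derived from 21 | C=C(C)[C@@]12CC[C@@H](C)[C@@](CC[Zn]Br)(C(=O)O1)[C@H]2CCC(=O)OC | intermediate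
24 | methyl 3-[(1R,2R,5S,8R)-2-methyl-7-oxo-1-[2-(2-oxo-2,5-dihydrofuran-3-yl)ethyl]-5-(prop-1-en-2-yl)-6-oxabicyclo[3.2.1]octan-8-yl]propanoate | C=C(C)[C@@]12CC[C@@H](C)[C@@](CCC3=CCOC3=O)(C(=O)O1)[C@H]2CCC(=O)OC | target

Total step count: 12. Longest linear sequence: 10 (steps 1–4, then 7–12).

Steps most likely to fail

Step 10 (labelled step).
- What may go wrong: single-electron reduction of the unactivated primary iodide may be slow. The primary radical may be diverted by 1,5-hydrogen transfer from the OCH2 group. The allyl cation may lose a proton instead of being captured by the ester.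
- Fallback (known chemistry): it sets out from 19. Bu3SnH and AIBN in refluxing benzene (slow addition) should effect the same 6-endo closure reductively. The allyl radical takes hydrogen at its CH2 terminus to give the isopropylidene cyclohexane F1.
- PhSeCl in CH2Cl2 at −78 °C should then trigger selenolactonisation by the axial ester, with loss of MeCl, to give the tertiary selenide F2.
- H2O2/pyridine should eliminate the selenoxide towards a methyl group, which comes back to the route at 20.

Step 7.
- What may go wrong: the exchange may stall at the mixed orthoester. At 140 °C the dienol may dehydrate or undergo a 1,5-hydrogen shift. The steric contact between the pseudo-axial silyloxyethyl arm and the isopropenyl group may erode the chair preference.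
- Fallback: a thio-Claisen rearrangement that runs near room temperature, setting out from 11 and 7. Compound 11 is thionated with 2,4-bis(4-methoxyphenyl)-1,3,2,4-dithiadiphosphetane 2,4-disulfide (toluene, 110 °C) to the thionolactone F3. Compound 7 is converted with CBr4/PPh3 into the allylic bromide F4.
- The enethiolate of F3 (KN(SiMe3)2, THF, −78 °C) is S-alkylated by F4 to the ketene O,S-acetal F5. This should rearrange at 25–60 °C to the quaternary thionolactone F6.
- S-Methylation with MeOTf and hydrolysis with aqueous NaHCO3 exchanges sulfur for oxygen and comes back to the route at 16.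

Step 8.
- What may go wrong: the γ-hydroxy ester may re-close to the lactone before it is iodinated. The silyl ether may be lost under the basic hydrolysis. The free alcohol may be O-methylated.
- Fallback: an irreversible SN2 opening, setting out from 16. PhSeNa (from PhSeSePh and NaBH4) in DMF at 110 °C attacks the two O-alkyl carbons (ring CH2 and ester CH3) and gives the seleno diacid F7, which cannot re-close.
- Me3SiCHN2 gives the seleno diester F8. MeI/NaI in DMF at 80 °C then exchanges the phenylselanyl group for iodide by way of the selenonium salt, which comes back to the route at 19.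

Further compounds
F1 | step 10 | methyl 1-[2-(tert-butyldimethylsilyloxy)ethyl]-2-(3-methoxy-3-oxopropyl)-6-methyl-3-(propan-2-ylidene)cyclohexane-1-carboxylate, configuration as in 19 | CC(C)=C1CC[C@@H](C)[C@@](CCO[Si](C)(C)C(C)(C)C)(C(=O)OC)[C@H]1CCC(=O)OC
F2 | step 10 | analogue of 20 with 2-(phenylselanyl)propan-2-yl in place of the isopropenyl group | CC(C)([Se]c1ccccc1)[C@@]12CC[C@@H](C)[C@@](CCO[Si](C)(C)C(C)(C)C)(C(=O)O1)[C@H]2CCC(=O)OC
F3 | step 7 | (3S,4S)-3-[2-(tert-butyldimethylsilyloxy)ethyl]-4-methyloxolane-2-thione | S=C1OC[C@@H](C)[C@@H]1CCO[Si](C)(C)C(C)(C)C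
F4 | step 7 | methyl 5-(bromomethyl)-6-methylhepta-4,6-dienoate, alkene geometry as in 7 | COC(=O)CC/C=C(/CBr)C(C)=C
F5 | step 7 | S-allyl ketene O,S-acetal, sulfur analogue of 15 | COC(=O)CC/C=C(/CSC1=C(CCO[Si](C)(C)C(C)(C)C)[C@H](C)CO1)C(C)=C
F6 | step 7 | thionolactone analogue of 16 | S=C1OC[C@@H](C)[C@]1(CCO[Si](C)(C)C(C)(C)C)[C@H](C(=C)C(C)=C)CCC(=O)OC
F7 | step 8 | diacid analogue of 19 with phenylselanyl in place of iodine | c1ccccc1[Se]C[C@@H](C)[C@@](CCO[Si](C)(C)C(C)(C)C)(C(=O)O)[C@H](C(=C)C(C)=C)CCC(=O)O
F8 | step 8 | dimethyl ester of F7 | c1ccccc1[Se]C[C@@H](C)[C@@](CCO[Si](C)(C)C(C)(C)C)(C(=O)OC)[C@H](C(=C)C(C)=C)CCC(=O)OC
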